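## Structural features

The target is an acyclic 8-O-4' neolignan with two benzene rings and no other ring: ring A (3,4,5-trimethoxyphenyl) is bonded through carbon to C7 of a propane chain C7–C8–C9, and ring B (4-allyl-2,6-dimethoxyphenyl) is bonded through its phenolic oxygen to C8. C7 carries a secondary benzylic hydroxyl and C9 a primary hydroxyl. C7 and C8 are adjacent stereocentres, both R, which places the C7 hydroxyl and the C8 aryloxy group threo (syn in the zigzag drawing of C9–C8–C7–ring A). Three elements are fragile: the C7 carbinol ionises easily under acid because ring A is electron-rich; the terminal allyl group of ring B migrates into conjugation under metal-hydride or strong-base conditions and is attacked by ozone, boranes and hydrogenation catalysts; and any intermediate with a carbonyl at C7 has an acidic C8–H and a β-oxygen at C9 that can eliminate. The skeleton is simple (three commercial-type pieces), so the real difficulty is absolute and relative control of the acyclic C7/C8 pair when the only resident director at C8 is a weakly basic aryl ether. The key step exploits the fact that the C7–C1 bond to ring A lies next to C8, whose ether oxygen sits between the methoxy oxygens at C2 and C6 of ring B; together with a carbonyl oxygen at C7 these donors form a multidentate pocket for magnesium. The two ortho substituents also twist the C8–O bond out of the plane of ring B, which makes that oxygen more ether-like and a better donor than in an unhindered aryl ether.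

## Logic of the disconnections

13 ⇒ 12. The O9–Si bond is added in the retrosynthetic sense. O9 must neither be deprotonated by an organomagnesium reagent nor bind magnesium in the bond-forming step, so the gain is in control, not in skeleton. The forward step must cleave a primary silyl ether without acid, which would ionise C7, and without strong base, which would move the allyl double bond.

12 ⇒ 7 + 9 (through 11 and 10). The C7–C1 bond to ring A is cut. It is the one C–C bond whose formation next to the existing C8 stereocentre can be steered by the oxygen array around C8. The cut removes one stereocentre and divides the molecule into a ring A nucleophile and a three-carbon electrophile that already carries ring B. The forward step demands attack on one carbonyl face only, through 10, and a nucleophile mild enough not to deprotonate C8.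

9 ⇒ 8. The C–Mg bond is traced to a C–Br bond. This reaches a commercial arene and asks only for a clean metal insertion.

7 ⇒ 5 (through 6). No skeletal bond is cut; the C7 oxidation level is raised to that of an ester. The reason is that 7 is configurationally labile at C8 and should exist only just before use, whereas 5 can be purified and stored. The forward reduction must stop at the aldehyde level, which requires 6 to survive until the hydride is quenched, and it must leave C8 untouched.

5 ⇒ 3 + 4. The C8–O bond to ring B is cut. This releases ring B with its allyl and methoxy groups as a commercial phenol and leaves a three-carbon hydroxy ester with a single stereocentre of opposite configuration. The forward step must be a substitution with complete inversion at a secondary carbon flanked by an ester and a silyloxymethyl group, using a phenol hindered by two ortho substituents.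

3 ⇒ 2 ⇒ 1. The O9–Si bond is removed and the two hydroxyls are tied back into the acetonide of the chiral pool. The gain is a commercial, enantiopure three-carbon unit with the configuration of L-serine. The forward demands are hydrolysis of the acetal without loss of the ester and silylation of the primary hydroxyl only.

## Other disconnections considered

Alternative 1: The cut is at C9–O9 and C8–H: the C9 hydroxyl is traced to a C9–Si bond and C8 to the internal carbon of a C8=C9 aryl enol ether, with silicon tethered to O7. The forward key step is the intramolecular hydrosilylation of the dimethylsilyl ether A1 under H2PtCl6 catalysis. It closes the five-membered oxasilolane A2 in the endo mode (Si to C9, H to C8); Tamao oxidation of the C–Si bond (H2O2, KF, KHCO3) would then give 13 directly.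
- In favour: hydrogen is delivered to C8 within a cyclic transition state anchored at C7. This 1,2-induction is a known reaction type for α-hydroxy enol ethers, leads to the syn (here threo) relation, and does not depend on the donor strength of an aryl ether oxygen. No epimerisable α-aryloxy carbonyl compound occurs, and O9 never needs a protecting group.
- Against it here: the Si–H/platinum couple has no built-in preference for the hindered, tethered 1,1-disubstituted enol ether over the unhindered terminal allyl group of ring B, so intermolecular hydrosilylation and migration of the allyl double bond are expected to compete. A1 combines an acid-labile aryl vinyl ether with an ionisable, electron-rich benzylic oxygen, while H2PtCl6 is a strong acid. C7 must already be a single enantiomer, which needs a separate enantioselective step and a non-trivial construction of the enol ether.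
- Comparison: structurally the direction of induction is reversed (C7 to C8 instead of C8 to C7) and the absolute configuration comes from a reagent or catalyst instead of the chiral pool. Mechanistically, tethered delivery is a more dependable source of the threo relation than chelation through an aryl ether; on this point and on protecting-group economy the alternative is the better plan. In steps after the key precursor it is equal (two from A1, two from 7). Enantioselective access to A1 is expected to take longer than the four steps to 7, and the conflict with the allyl group is the deciding weakness.

Alternative 2: The cut is the central C7–C8 bond. The forward key step is the addition of the Z-configured γ-aryloxyallyl diisopinocampheylborane A3 to 3,4,5-trimethoxybenzaldehyde A4 through a closed six-membered chair transition state. It would give A5 with both stereocentres formed at once: the Z geometry translates into the syn (threo) relation and the isopinocampheyl groups choose the aldehyde face.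
- In favour: it is the most convergent cut, A4 is a cheap commercial aldehyde, and relative and absolute configuration are set together by reagent control without any reliance on chelation. In stereochemical predictability and in the number of centres set per step the alternative is better than the chosen plan.
- Against it here: A5 carries no allyl group on ring B and has a vinyl group that must become C9 by ozonolysis and NaBH4 reduction. The ring B allyl group cannot be present during that cleavage, because two terminal monosubstituted alkenes cannot be told apart. It would have to be introduced afterwards at the position para to the ether oxygen, which is not where electrophiles attack a 1,2,3-trioxygenated ring. A halogen placed there in advance would not survive the allylic lithiation needed to make A3. That lithiation of an aryl allyl ether with two methoxy groups also invites ring metalation and Wittig rearrangement, and two stoichiometric isopinocampheyl groups are sacrificed.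
- Comparison: on structure (convergence) and mechanism (closed transition state) the alternative is superior. On step economy it is shorter up to A5 (about three steps), but the repair after coupling (cleavage, reduction, late allyl installation, probably with hydroxyl protection) is expected to make the whole sequence longer than the seven steps chosen. The chosen plan carries the allyl group untouched from commercial 4. For analogues without an alkene on ring B this alternative would be the stronger plan.

Alternative 3: The cut is the C8–C9 bond. In the forward key step the aryloxyacetaldehyde A6 forms an enamine with a diarylprolinol silyl ether, and this enamine adds to formaldehyde A7; hydrolysis would release A8, with C8 set by the shielding group of the catalyst.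
- In favour: the step is catalytic, uses achiral and cheap inputs, gives access to either enantiomer, and avoids the phosphine oxide waste of an inversion step. Silylation of A8 at O9 would give 7, so it feeds the same C7–ring A bond formation.
- Against it here: A8 is an α-aryloxy-β-hydroxy aldehyde. Its C8–H is more acidic than in a simple aldehyde and the amine catalyst is still present, so racemisation through the product enamine, β-elimination of water and hemiacetal oligomerisation are all plausible. Such products are normally trapped in situ by reduction or olefination, which is not possible here because the aldehyde is needed. The subsequent silylation also needs a base.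
- Comparison: structurally it solves only C8 and leaves the C7 question exactly as in the chosen plan (equal there). In step count it is equal: about four steps from 4 to 7 (O-alkylation with a masked bromoacetaldehyde, unmasking, hydroxymethylation, silylation) against four steps from 1. In atom economy and catalytic character it is better. In configurational security at C8 it is weaker, because the chosen plan fixes C8 by a stereospecific SN2 inversion of a chiral-pool centre and carries it as a stable ester until just before use.

Key step: step 6

Remark on atom labels: C7 is the carbinol carbon, C8 the aryloxy-bearing carbon and C9 the hydroxymethyl carbon; ring A is the 3,4,5-trimethoxyphenyl ring and ring B the 4-allyl-2,6-dimethoxyphenyl ring.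
Assumption on the chiral pool: commercial methyl (S)-2,2-dimethyl-1,3-dioxolane-4-carboxylate (the acetonide of L-serine-derived methyl L-glycerate) is used in place of L-serine, which spares the diazotisation and esterification.
Assumption on A3: the isopinocampheyl groups are drawn as those from (+)-α-pinene, taken to deliver the allyl unit to the si face of A4.

## Route

**Step 1**
Reactants: 1 methyl (S)-2,2-dimethyl-1,3-dioxolane-4-carboxylate
Product: 2 methyl (S)-2,3-dihydroxypropanoate
Conditions: Dowex 50W (H+ form), MeOH–H2O 9:1, rt; filter, concentrate, toluene azeotrope
Reagents that add atoms: none
Why: Acid-catalysed acetal hydrolysis: only the dioxolane C–O bonds at the acetal carbon are broken, the ester is safe because exchange with the methanol solvent is degenerate, and C2 is untouched, so the S configuration is carried through.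

**Step 2**
Reactants: 2 methyl (S)-2,3-dihydroxypropanoate
Product: 3 methyl (S)-3-[(tert-butyldiphenylsilyl)oxy]-2-hydroxypropanoate
Conditions: TBDPSCl (1.05 equiv), imidazole (2.2 equiv), CH2Cl2, −10 → 0 °C
Reagents that add atoms: tert-butyldiphenylsilyl chloride, CC(C)(C)[Si](Cl)(c1ccccc1)c1ccccc1
Why: Regioselective O-silylation: the bulky chlorosilane, activated by imidazole, should react with the unhindered primary hydroxyl much faster than with the secondary one, which is hindered and made less nucleophilic by the adjacent ester; C2 is not involved.

**Step 3**
Reactants: 3 methyl (S)-3-[(tert-butyldiphenylsilyl)oxy]-2-hydroxypropanoate; 4 4-allyl-2,6-dimethoxyphenol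
Product: 5 methyl (R)-2-(4-allyl-2,6-dimethoxyphenoxy)-3-[(tert-butyldiphenylsilyl)oxy]propanoate
Conditions: PPh3 (1.5 equiv), DIAD (1.5 equiv), toluene, 0 °C → rt
Reagents that add atoms: none
Why: Mitsunobu etherification: PPh3/DIAD activate the secondary hydroxyl in situ and the phenoxide of 4, acidic enough to protonate the betaine, displaces it by SN2 with inversion, so the S-configured C2 of 3 becomes the R-configured C8 of 5; the adjacent ester favours SN2 over ionisation, and the neutral medium leaves the silyl ether, the allyl group and the C8–H alone.

**Step 4**
Reactants: 5 methyl (R)-2-(4-allyl-2,6-dimethoxyphenoxy)-3-[(tert-butyldiphenylsilyl)oxy]propanoate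
Product: 7 (R)-2-(4-allyl-2,6-dimethoxyphenoxy)-3-[(tert-butyldiphenylsilyl)oxy]propanal, via diisobutylaluminium hemiacetal 6 (not isolated)
Conditions: iBu2AlH (1.1 equiv), CH2Cl2, −78 °C; MeOH, −78 °C; aq KNaC4H4O6 (potassium sodium tartrate), rt; crude 7 dried and used at once
Reagents that add atoms: none
Why: Partial reduction of an ester with iBu2AlH: hydride transfer gives the tetrahedral hemiacetal 6, which should be held at −78 °C by coordination of aluminium to the neighbouring aryloxy and methoxy oxygens and release 7 only on hydrolysis after the excess hydride is destroyed; no base is present, so C8 keeps its R configuration, and 7 is used crude because α-aryloxy aldehydes epimerise and hydrate on storage or on silica.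

**Step 5**
Reactants: 8 5-bromo-1,2,3-trimethoxybenzene
Product: 9 3,4,5-trimethoxyphenylmagnesium bromide (about 1 M titrated solution, used directly)
Conditions: Mg turnings (iodine-activated), THF, rt → 45 °C
Reagents that add atoms: magnesium, [Mg]
Why: Grignard reagent formation by direct insertion of magnesium into the aryl C–Br bond; the methoxy groups are inert, and the concentrated solution keeps the THF share small in the next step.

**Step 6**
Reactants: 7 (R)-2-(4-allyl-2,6-dimethoxyphenoxy)-3-[(tert-butyldiphenylsilyl)oxy]propanal; 9 3,4,5-trimethoxyphenylmagnesium bromide
Product: 12 (1R,2R)-2-(4-allyl-2,6-dimethoxyphenoxy)-3-[(tert-butyldiphenylsilyl)oxy]-1-(3,4,5-trimethoxyphenyl)propan-1-ol, via magnesium bromide chelate 10 (not isolated), via bromomagnesium alkoxide 11 (not isolated)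
Conditions: 7, MgBr2·OEt2 (3 equiv), CH2Cl2, −78 °C, 30 min; then 9 (1.5 equiv, THF below about 10 vol %), −78 → −50 °C; aq NH4Cl
Reagents that add atoms: none
Why: Nucleophilic 1,2-addition of an aryl Grignard reagent to an aldehyde held in a magnesium chelate (Cram-chelate model; the closest known reaction type is the chelation-controlled Grignard addition to α-alkoxy aldehydes that gives syn 1,2-diol monoethers). MgBr2 binds the C7 carbonyl oxygen and the C8 aryloxy oxygen, with one ortho methoxy oxygen of ring B as a third donor, to give the five-membered chelate 10, in which the C7–C8 rotamer is locked with C=O and C8–O syn-periplanar. The aryl group of 9 is then delivered to the carbonyl face on the side of the C8 hydrogen, away from the CH2OSi arm, which forms the C7–ring A bond and, through alkoxide 11, the R configuration at C7, that is the threo (7R,8R) pair; no ring is closed. The new stereocentre is therefore controlled by the resident C8 centre (1,2-induction), whose R configuration was fixed in step 3. The selectivity needed is chelate attack over open Felkin–Anh attack and over a six-membered chelate through O9, both of which would lead to the erythro epimer. It should be secured by the bulky, non-coordinating tert-butyldiphenylsilyl group on O9, by the two ortho substituents that twist the C8–O–aryl unit out of conjugation and raise the basicity of the ether oxygen, by the weakly coordinating solvent CH2Cl2, and by premixing with excess MgBr2·OEt2 before 9 arrives. The low temperature and the modest basicity of an aryl Grignard reagent should keep enolisation of 7 (loss of C8 integrity) and β-elimination of silanolate in check. The allyl group, the silyl ether and the aryl ethers are inert under these conditions.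

**Step 7**
Reactants: 12 (1R,2R)-2-(4-allyl-2,6-dimethoxyphenoxy)-3-[(tert-butyldiphenylsilyl)oxy]-1-(3,4,5-trimethoxyphenyl)propan-1-ol
Product: 13 (1R,2R)-2-(4-allyl-2,6-dimethoxyphenoxy)-1-(3,4,5-trimethoxyphenyl)propane-1,3-diol
Conditions: Bu4NF (1.5 equiv), AcOH (1.5 equiv), THF, 0 °C → rt
Reagents that add atoms: none
Why: Fluoride-induced desilylation driven by the strong Si–F bond; acetic acid buffers the alkoxide, so the medium stays near neutral, which protects the acid-labile benzylic C7 carbinol from ionisation and the allyl group from base-induced migration, and no bond at C7 or C8 is touched, so the (7R,8R) configuration is retained.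

## Compound list

1 | methyl (S)-2,2-dimethyl-1,3-dioxolane-4-carboxylate | COC(=O)[C@@H]1COC(C)(C)O1 | starting material
2 | methyl (S)-2,3-dihydroxypropanoate | COC(=O)[C@@H](O)CO | intermediate
3 | methyl (S)-3-[(tert-butyldiphenylsilyl)oxy]-2-hydroxypropanoate | COC(=O)[C@@H](O)CO[Si](c1ccccc1)(c1ccccc1)C(C)(C)C | intermediate
4 | 4-allyl-2,6-dimethoxyphenol | C=CCc1cc(OC)c(O)c(OC)c1 | starting material
5 | methyl (R)-2-(4-allyl-2,6-dimethoxyphenoxy)-3-[(tert-butyldiphenylsilyl)oxy]propanoate | C=CCc1cc(OC)c(O[C@H](CO[Si](c2ccccc2)(c2ccccc2)C(C)(C)C)C(=O)OC)c(OC)c1 | intermediate
6 | diisobutylaluminium hemiacetal: diisobutylaluminium (2R)-2-(4-allyl-2,6-dimethoxyphenoxy)-3-[(tert-butyldiphenylsilyl)oxy]-1-methoxypropan-1-olate, configuration at C1 not defined, formed in the flask only | C=CCc1cc(OC)c(O[C@H](CO[Si](c2ccccc2)(c2ccccc2)C(C)(C)C)C(OC)O[Al](CC(C)C)CC(C)C)c(OC)c1 | intermediate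
7 | (R)-2-(4-allyl-2,6-dimethoxyphenoxy)-3-[(tert-butyldiphenylsilyl)oxy]propanal | C=CCc1cc(OC)c(O[C@H](CO[Si](c2ccccc2)(c2ccccc2)C(C)(C)C)C=O)c(OC)c1 | intermediate
8 | 5-bromo-1,2,3-trimethoxybenzene | COc1cc(Br)cc(OC)c1OC | starting material
9 | 3,4,5-trimethoxyphenylmagnesium bromide | COc1cc([Mg]Br)cc(OC)c1OC | intermediate
10 | magnesium bromide chelate: 1:1 complex of 7 and MgBr2, magnesium bound to the C7 carbonyl oxygen, the C8 aryloxy oxygen and one ortho methoxy oxygen, formed in the flask only | C=CCc1cc(OC)c(O[C@H](CO[Si](c2ccccc2)(c2ccccc2)C(C)(C)C)C=O)c(OC)c1.Br[Mg]Br | intermediate
11 | bromomagnesium alkoxide: bromomagnesium (1R,2R)-2-(4-allyl-2,6-dimethoxyphenoxy)-3-[(tert-butyldiphenylsilyl)oxy]-1-(3,4,5-trimethoxyphenyl)propan-1-olate, formed in the flask only | C=CCc1cc(OC)c(O[C@H](CO[Si](c2ccccc2)(c2ccccc2)C(C)(C)C)[C@H](O[Mg]Br)c2cc(OC)c(OC)c(OC)c2)c(OC)c1 | intermediate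
12 | (1R,2R)-2-(4-allyl-2,6-dimethoxyphenoxy)-3-[(tert-butyldiphenylsilyl)oxy]-1-(3,4,5-trimethoxyphenyl)propan-1-ol | C=CCc1cc(OC)c(O[C@H](CO[Si](c2ccccc2)(c2ccccc2)C(C)(C)C)[C@H](O)c2cc(OC)c(OC)c(OC)c2)c(OC)c1 | intermediate
13 | (1R,2R)-2-(4-allyl-2,6-dimethoxyphenoxy)-1-(3,4,5-trimethoxyphenyl)propane-1,3-diol | C=CCc1cc(OC)c(O[C@H](CO)[C@H](O)c2cc(OC)c(OC)c(OC)c2)c(OC)c1 | target

## Step count and least certain steps

Total step count: 7. Longest linear sequence: 6 steps (1 → 2 → 3 → 5 → 7 → 12 → 13, that is steps 1, 2, 3, 4, 6 and 7); step 5 is a one-step branch that supplies 9.

Step 6 (key step). The most likely failure is poor facial selectivity. The open Felkin–Anh pathway competes whenever the chelate is incompletely formed: an aryl ether oxygen is a weaker donor than an alkyl ether oxygen, and the THF that comes in with 9 competes for magnesium. A second failure mode is proton abstraction at C8 by 9, which would erode the C8 configuration. The fallback replaces C–C bond formation under chelate control by carbonyl reduction under Felkin–Anh control. It sets out from 5, which is converted with MeNHOMe·HCl and iPrMgCl (THF, −20 °C) into the Weinreb amide (R)-2-(4-allyl-2,6-dimethoxyphenoxy)-3-[(tert-butyldiphenylsilyl)oxy]-N-methoxy-N-methylpropanamide F1. F1 takes up 9 (THF, −20 → 0 °C) and stops at the ketone (R)-2-(4-allyl-2,6-dimethoxyphenoxy)-3-[(tert-butyldiphenylsilyl)oxy]-1-(3,4,5-trimethoxyphenyl)propan-1-one F2. Reduction of F2 with the bulky, non-chelating hydride K[HB(sBu)3] (THF, −78 °C) should occur anti to the perpendicular aryloxy group and give the threo alcohol, so the route is rejoined at 12. Material from step 6 of unsatisfactory diastereomeric purity can be converged on F2 by oxidation with Dess–Martin periodinane and sent through the same reduction.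

Step 3. The most likely failure is sluggish or incomplete substitution, because 4 is flanked by two ortho methoxy groups and the carbinol of 3 by an ester and a silyloxymethyl group. The activated alcohol can then be diverted to elimination or to alkylation of the hydrazide by-product. The fallback replaces the redox condensation by sulfonate activation and displacement in two stages. It sets out from 3: Tf2O and 2,6-lutidine (CH2Cl2, −78 °C) give the triflate methyl (S)-3-[(tert-butyldiphenylsilyl)oxy]-2-[(trifluoromethylsulfonyl)oxy]propanoate F3. F3 reacts with the phenoxide of 4 (4, K2CO3, MeCN, −20 → 0 °C) by SN2 with inversion, since α-triflyloxy esters are very reactive SN2 electrophiles, and the route is rejoined at 5.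

Step 4. The most likely failure is over-reduction to the primary alcohol if 6 collapses before the quench, or erosion of the C8 configuration by enolisation of 7 during work-up. The fallback is full reduction followed by oxidation under base-free conditions. It sets out from 5: LiBH4 (THF, 0 °C → rt) gives the alcohol (S)-2-(4-allyl-2,6-dimethoxyphenoxy)-3-[(tert-butyldiphenylsilyl)oxy]propan-1-ol F4 (the descriptor changes by priority rules only, not in space). Oxidation of F4 with Dess–Martin periodinane and NaHCO3 (CH2Cl2, 0 °C) rejoins the route at 7.

## Further compounds

F1 | step 6 | (R)-2-(4-allyl-2,6-dimethoxyphenoxy)-3-[(tert-butyldiphenylsilyl)oxy]-N-methoxy-N-methylpropanamide | C=CCc1cc(OC)c(O[C@H](CO[Si](c2ccccc2)(c2ccccc2)C(C)(C)C)C(=O)N(C)OC)c(OC)c1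
F2 | step 6 | (R)-2-(4-allyl-2,6-dimethoxyphenoxy)-3-[(tert-butyldiphenylsilyl)oxy]-1-(3,4,5-trimethoxyphenyl)propan-1-one | C=CCc1cc(OC)c(O[C@H](CO[Si](c2ccccc2)(c2ccccc2)C(C)(C)C)C(=O)c2cc(OC)c(OC)c(OC)c2)c(OC)c1
F3 | step 3 | methyl (S)-3-[(tert-butyldiphenylsilyl)oxy]-2-[(trifluoromethylsulfonyl)oxy]propanoate | COC(=O)[C@@H](OS(=O)(=O)C(F)(F)F)CO[Si](c1ccccc1)(c1ccccc1)C(C)(C)C
F4 | step 4 | (S)-2-(4-allyl-2,6-dimethoxyphenoxy)-3-[(tert-butyldiphenylsilyl)oxy]propan-1-ol | C=CCc1cc(OC)c(O[C@H](CO[Si](c2ccccc2)(c2ccccc2)C(C)(C)C)CO)c(OC)c1
A1 | alternative 1 | (R)-{[2-(4-allyl-2,6-dimethoxyphenoxy)-1-(3,4,5-trimethoxyphenyl)prop-2-en-1-yl]oxy}dimethylsilane | C=CCc1cc(OC)c(OC(=C)[C@H](O[SiH](C)C)c2cc(OC)c(OC)c(OC)c2)c(OC)c1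
A2 | alternative 1 | (4S,5R)-4-(4-allyl-2,6-dimethoxyphenoxy)-2,2-dimethyl-5-(3,4,5-trimethoxyphenyl)-1,2-oxasilolane | C[Si]1(C)C[C@@H](Oc2c(OC)cc(CC=C)cc2OC)[C@@H](c2cc(OC)c(OC)c(OC)c2)O1
A3 | alternative 2 | [(Z)-3-(2,6-dimethoxyphenoxy)prop-2-en-1-yl]bis[(1R,2S,3R,5R)-2,6,6-trimethylbicyclo[3.1.1]heptan-3-yl]borane | COc1cccc(OC)c1O/C=C\CB([C@@H]1C[C@@H]2C[C@H]([C@H]1C)C2(C)C)[C@@H]1C[C@@H]2C[C@H]([C@H]1C)C2(C)C
A4 | alternative 2 | 3,4,5-trimethoxybenzaldehyde | COc1cc(C=O)cc(OC)c1OC
A5 | alternative 2 | (1R,2R)-2-(2,6-dimethoxyphenoxy)-1-(3,4,5-trimethoxyphenyl)but-3-en-1-ol | COc1cccc(OC)c1O[C@H](C=C)[C@H](O)c1cc(OC)c(OC)c(OC)c1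
A6 | alternative 3 | (4-allyl-2,6-dimethoxyphenoxy)acetaldehyde | C=CCc1cc(OC)c(OCC=O)c(OC)c1
A7 | alternative 3 | formaldehyde | C=O
A8 | alternative 3 | (R)-2-(4-allyl-2,6-dimethoxyphenoxy)-3-hydroxypropanal | C=CCc1cc(OC)c(O[C@H](CO)C=O)c(OC)c1
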